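The locants C3a–C8a of the 3‑methylideneoctahydrocyclohepta[b]furan‑2‑one core are used. Its carbons C8a–C8–C7–C6–C5, with the C5 oxygen, are treated as a pyranose (C8a anomeric, O‑5 the ring oxygen), built de novo by an asymmetric hetero‑Diels–Alder reaction and then decorated. Everything rests on the ring‑fusion bond C3a–C8a. An indium Barbier reaction of a lactol carrying a (Z)‑2‑(bromomethyl)enoate arm on C5 adds the allylmetal to the masked aldehyde. In one operation this opens the pyran, closes the seven‑membered carbocycle and lets the new C8a alkoxide form the cis‑fused α‑methylene γ‑lactone. The precursor is a 2,3‑dihydroxy lactol bearing the alkynyl side chain at C7.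

Key step: step 12

Remark (assumption): the (1S,2R)‑aminoindanol‑derived chromium catalyst is taken to give the (2R,3S)‑dihydropyranone; if the facial sense proves opposite, its mirror image is used.
Remark (assumption): the anomeric centre of the 4‑methoxybenzyl glycosides is drawn 1,2‑trans, as expected from epoxide opening; its configuration is irrelevant because it later becomes a lactol.
In the pyran intermediates the anomeric carbon is the future C8a, followed round the ring by the future C8, C7, C6 and C5.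

Step 1
Reactants: 1 (E)-4-methoxybut-3-en-2-one
Product: 3 (E)-1-methoxypent-1-en-3-one, via lithium dienolate 2 (not isolated)
Conditions: LiN(iPr)2, THF, −78 °C; MeI, −78 → −20 °C
Reagents that add atoms: iodomethane, CI
Why: Kinetic deprotonation of the vinylogous ester at its methyl group and C‑methylation of the cross‑conjugated enolate (Stork–Danheiser‑type α'‑alkylation) should add the carbon that becomes the C6 methyl, with no stereocentre formed.

Step 2
Reactants: 3 (E)-1-methoxypent-1-en-3-one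
Product: 4 (1E,3Z)-1-methoxy-3-(trimethylsilyloxy)penta-1,3-diene
Conditions: Me3SiOTf, Et3N, Et2O, 0 °C
Reagents that add atoms: trimethylsilyl trifluoromethanesulfonate, C[Si](C)(C)OS(=O)(=O)C(F)(F)F
Why: Soft enolisation of the ethyl ketone (amine/silyl triflate silyl enol ether formation) should give the (Z)‑enol ether, whose methyl lies trans to the diene backbone and so sits "outside" in the cycloaddition.

Step 3
Reactants: 4 (1E,3Z)-1-methoxy-3-(trimethylsilyloxy)penta-1,3-diene; 5 3-(tert-butyldimethylsilyloxy)propanal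
Product: 7 (2R,3S)-2-[2-(tert-butyldimethylsilyloxy)ethyl]-3-methyl-2,3-dihydro-4H-pyran-4-one, via cycloadduct 6 (not isolated)
Conditions: (C27H29NO2)CrCl [tridentate Schiff base of 3-(1-adamantyl)-2-hydroxy-5-methylbenzaldehyde and (1S,2R)-1-aminoindan-2-ol; trivalent chromium] (3 mol %), 4 Å MS, rt; then CF3CO2H (cat.), CH2Cl2, 0 °C
Reagents that add atoms: none
Why: A catalyst‑controlled, endo‑selective hetero‑Diels–Alder reaction on the tridentate Schiff‑base chromium Lewis acid, the catalyst class suited to 4‑substituted silyloxydienes, should set the future C5 (aldehyde face chosen by the catalyst) and the future C6 (cis, from the endo mode and the Z enol ether), after which acid cleaves the silyl enol ether and eliminates methanol without disturbing the cis relationship.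

Step 4
Reactants: 7 (2R,3S)-2-[2-(tert-butyldimethylsilyloxy)ethyl]-3-methyl-2,3-dihydro-4H-pyran-4-one
Product: 9 (2R,3S,5S,6R)-6-[2-(tert-butyldimethylsilyloxy)ethyl]-3-hydroxy-2-[(4-methoxybenzyl)oxy]-5-methyltetrahydro-4H-pyran-4-one, via epoxide 8 (not isolated)
Conditions: dimethyldioxirane, acetone/CH2Cl2, −40 → 0 °C; evaporate; 4-MeOC6H4CH2OH, ZnCl2, THF, −78 → 0 °C
Reagents that add atoms: dimethyldioxirane, CC1(C)OO1; 4-methoxybenzyl alcohol, COc1ccc(CO)cc1
Why: Glycal‑type epoxidation of the enol ether by the neutral dioxirane should occur on the face opposite the pseudoaxial methyl and the side chain, which fixes the future C8 oxygen, and Lewis‑acid‑assisted alcoholysis at the acetal carbon with inversion should give the 1,2‑trans glycoside.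

Step 5
Reactants: 10 (S)-but-3-yn-2-ol
Product: 11 (S)-(but-3-yn-2-yloxy)triisopropylsilane
Conditions: iPr3SiCl, imidazole, DMF, rt
Reagents that add atoms: chlorotriisopropylsilane, CC(C)[Si](Cl)(C(C)C)C(C)C
Why: Standard O‑silylation leaves the purchased carbinol centre untouched, and the triisopropylsilyl ether is chosen to outlast the later selective removal of a primary tert‑butyldimethylsilyl ether.

Step 6
Reactants: 9 (2R,3S,5S,6R)-6-[2-(tert-butyldimethylsilyloxy)ethyl]-3-hydroxy-2-[(4-methoxybenzyl)oxy]-5-methyltetrahydro-4H-pyran-4-one; 11 (S)-(but-3-yn-2-yloxy)triisopropylsilane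
Product: 13 (2R,3R,4R,5S,6R)-6-[2-(tert-butyldimethylsilyloxy)ethyl]-2-[(4-methoxybenzyl)oxy]-5-methyl-4-[(3S)-3-(triisopropylsilyloxy)but-1-yn-1-yl]tetrahydro-2H-pyran-3,4-diol, via lithium acetylide 12 (not isolated)
Conditions: 11 (4 equiv), n-BuLi, THF, −78 °C; then 9 pre-stirred with anhydrous CeCl3, THF, −78 °C; aq. NH4Cl
Reagents that add atoms: none
Why: 1,2‑Addition of the acetylide to the CeCl3‑activated ketone (one equivalent is spent on the free hydroxyl and the cerium salt suppresses enolisation) should occur by axial attack on the chair pyranoside from the face opposite the axial C‑methyl, which sets the future C7 with the alkyne axial and the tertiary hydroxyl equatorial.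

Step 7
Reactants: 13 (2R,3R,4R,5S,6R)-6-[2-(tert-butyldimethylsilyloxy)ethyl]-2-[(4-methoxybenzyl)oxy]-5-methyl-4-[(3S)-3-(triisopropylsilyloxy)but-1-yn-1-yl]tetrahydro-2H-pyran-3,4-diol
Product: 14 (2R,3R,4R,5S,6R)-6-(2-hydroxyethyl)-2-[(4-methoxybenzyl)oxy]-5-methyl-4-[(3S)-3-(triisopropylsilyloxy)but-1-yn-1-yl]tetrahydro-2H-pyran-3,4-diol
Conditions: HF·pyridine, pyridine, THF, 0 °C
Reagents that add atoms: none
Why: Buffered fluoride desilylation should cleave the primary tert‑butyldimethylsilyl ether much faster than the secondary triisopropylsilyl ether and leave the glycosidic acetal intact.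

Step 8
Reactants: 14 (2R,3R,4R,5S,6R)-6-(2-hydroxyethyl)-2-[(4-methoxybenzyl)oxy]-5-methyl-4-[(3S)-3-(triisopropylsilyloxy)but-1-yn-1-yl]tetrahydro-2H-pyran-3,4-diol
Product: 15 2-[(2R,3S,4R,5R,6R)-4,5-dihydroxy-6-[(4-methoxybenzyl)oxy]-3-methyl-4-[(3S)-3-(triisopropylsilyloxy)but-1-yn-1-yl]tetrahydro-2H-pyran-2-yl]acetaldehyde
Conditions: TEMPO (cat.), PhI(OAc)2, CH2Cl2, rt
Reagents that add atoms: none
Why: Oxoammonium (TEMPO) oxidation is selective for the primary alcohol over the hindered secondary and the tertiary hydroxyl, and it stops at the aldehyde, whose carbon is the future C3a.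

Step 9
Reactants: 15 2-[(2R,3S,4R,5R,6R)-4,5-dihydroxy-6-[(4-methoxybenzyl)oxy]-3-methyl-4-[(3S)-3-(triisopropylsilyloxy)but-1-yn-1-yl]tetrahydro-2H-pyran-2-yl]acetaldehyde; 16 methyl acrylate
Product: 17 methyl 2-{1-hydroxy-2-[(2R,3S,4R,5R,6R)-4,5-dihydroxy-6-[(4-methoxybenzyl)oxy]-3-methyl-4-[(3S)-3-(triisopropylsilyloxy)but-1-yn-1-yl]tetrahydro-2H-pyran-2-yl]ethyl}prop-2-enoate (both carbinol epimers)
Conditions: 16 (5 equiv), DABCO (1 equiv), MeOH, rt
Reagents that add atoms: none
Why: The Morita–Baylis–Hillman reaction tolerates the free hydroxyls (a protic medium accelerates it), and the new carbinol centre needs no control because the next step destroys it.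

Step 10
Reactants: 17 methyl 2-{1-hydroxy-2-[(2R,3S,4R,5R,6R)-4,5-dihydroxy-6-[(4-methoxybenzyl)oxy]-3-methyl-4-[(3S)-3-(triisopropylsilyloxy)but-1-yn-1-yl]tetrahydro-2H-pyran-2-yl]ethyl}prop-2-enoate
Product: 18 methyl (2Z)-2-(bromomethyl)-4-[(2R,3S,4R,5R,6R)-4,5-dihydroxy-6-[(4-methoxybenzyl)oxy]-3-methyl-4-[(3S)-3-(triisopropylsilyloxy)but-1-yn-1-yl]tetrahydro-2H-pyran-2-yl]but-2-enoate
Conditions: NBS, Me2S, CH2Cl2, −20 → 0 °C
Reagents that add atoms: N-bromosuccinimide, O=C1CCC(=O)N1Br
Why: The bromosulfonium reagent activates only the allylic alcohol, and bromide then enters with allylic transposition (SN2′ bromination of a Baylis–Hillman adduct) to give the favoured (Z)‑2‑(bromomethyl)enoate, with the ester trans to the chain.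

Step 11
Reactants: 18 methyl (2Z)-2-(bromomethyl)-4-[(2R,3S,4R,5R,6R)-4,5-dihydroxy-6-[(4-methoxybenzyl)oxy]-3-methyl-4-[(3S)-3-(triisopropylsilyloxy)but-1-yn-1-yl]tetrahydro-2H-pyran-2-yl]but-2-enoate
Product: 19 methyl (2Z)-2-(bromomethyl)-4-[(2R,3S,4R,5R)-4,5,6-trihydroxy-3-methyl-4-[(3S)-3-(triisopropylsilyloxy)but-1-yn-1-yl]tetrahydro-2H-pyran-2-yl]but-2-enoate (anomers)
Conditions: DDQ, CH2Cl2/pH 7 buffer (10:1), 0 °C → rt
Reagents that add atoms: none
Why: Oxidative cleavage of the 4‑methoxybenzyl acetal (benzylic hydride abstraction by DDQ, then hydrolysis) should release the lactol under neutral conditions that spare the allylic bromide, the alkyne and the silyl ether.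

Step 12
Reactants: 19 methyl (2Z)-2-(bromomethyl)-4-[(2R,3S,4R,5R)-4,5,6-trihydroxy-3-methyl-4-[(3S)-3-(triisopropylsilyloxy)but-1-yn-1-yl]tetrahydro-2H-pyran-2-yl]but-2-enoate
Product: 22 (3aS,5R,6S,7R,8S,8aR)-5,7,8-trihydroxy-6-methyl-3-methylidene-7-[(3S)-3-(triisopropylsilyloxy)but-1-yn-1-yl]octahydro-2H-cyclohepta[b]furan-2-one, via allylindium lactol 20 (not isolated), via hydroxy ester 21 (not isolated)
Conditions: In powder (zerovalent indium, 4 equiv), THF/H2O (1:1), 0.005 M, rt → 40 °C; aq. NH4Cl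
Reagents that add atoms: none
Why: Indium inserts into the allylic C–Br bond of 19 to give an allylindium (20) that survives water and the free hydroxyls, while the lactol is in equilibrium with a little of its hydroxy aldehyde; the γ‑carbon of the allylmetal (future C3a) then bonds to the aldehyde carbon (future C8a) through a six‑membered chair transition state, with the double bond shifting into the exocyclic position (intramolecular Barbier‑type 2‑(alkoxycarbonyl)allylation). The closest known reactions are the aqueous indium allylation of unprotected aldose lactols with 2‑(bromomethyl)acrylates and intramolecular indium or Nozaki–Hiyama–Kishi cyclisations of such bromides onto aldehydes that give ring‑fused α‑methylene lactones. The cycloheptane closes by 7‑exo‑trig attack on the carbonyl carbon, and the resulting C8a alkoxide closes the γ‑lactone by 5‑exo‑trig acyl substitution at the methyl ester (21 to 22), expelling methanol so that the carbonyl addition cannot revert. C3a is set by the (Z)‑allyl geometry, which holds the C4 methylene axial in the chair and so gives the syn adduct, that is the cis ring fusion; C8a is set by the free C8 hydroxyl, which chelates indium together with the aldehyde oxygen and exposes the carbonyl face on the side of H‑8, a face the tether reaches with C3a gauche to C7, so that O‑8a and O‑8 end up threo (trans on the ring). The step needs ring closure to win over intermolecular allylation and protonolysis of the C–In bond, and it needs the cis‑fused threo isomer; the first should be secured by high dilution, the low stationary concentration of aldehyde, a tether substituted at four of its five atoms (C5 to C8) and the absence of a second electrophile (the side‑chain ketone is still an alkyne), the second by the fixed alkene geometry and the unprotected C8 hydroxyl.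

Step 13
Reactants: 22 (3aS,5R,6S,7R,8S,8aR)-5,7,8-trihydroxy-6-methyl-3-methylidene-7-[(3S)-3-(triisopropylsilyloxy)but-1-yn-1-yl]octahydro-2H-cyclohepta[b]furan-2-one
Product: 23 (3aS,5R,6S,7R,8S,8aR)-5-(tert-butyldimethylsilyloxy)-7,8-dihydroxy-6-methyl-3-methylidene-7-[(3S)-3-(triisopropylsilyloxy)but-1-yn-1-yl]octahydro-2H-cyclohepta[b]furan-2-one
Conditions: tBuMe2SiCl (1.1 equiv), imidazole, DMF, 0 °C → rt
Reagents that add atoms: tert-butylchlorodimethylsilane, CC(C)(C)[Si](C)(C)Cl
Why: Silylation should select the unhindered C5 hydroxyl over the C8 hydroxyl (flanked by the quaternary C7) and the tertiary C7 hydroxyl, which leaves O‑8 as the only acylable oxygen and prevents later base‑induced addition of O‑5 to the methylene lactone.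

Step 14
Reactants: 23 (3aS,5R,6S,7R,8S,8aR)-5-(tert-butyldimethylsilyloxy)-7,8-dihydroxy-6-methyl-3-methylidene-7-[(3S)-3-(triisopropylsilyloxy)but-1-yn-1-yl]octahydro-2H-cyclohepta[b]furan-2-one; 24 (S)-2-methylbutanoic acid
Product: 26 (3aS,5R,6S,7R,8S,8aR)-5-(tert-butyldimethylsilyloxy)-7-hydroxy-6-methyl-3-methylidene-2-oxo-7-[(3S)-3-(triisopropylsilyloxy)but-1-yn-1-yl]octahydro-2H-cyclohepta[b]furan-8-yl (2S)-2-methylbutanoate, via mixed anhydride 25 (not isolated)
Conditions: 24, 2,4,6-Cl3C6H2COCl, Et3N, THF, rt; then 23, DMAP, toluene, rt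
Reagents that add atoms: none
Why: Yamaguchi esterification acylates the only remaining secondary hydroxyl (C8), the tertiary C7 hydroxyl being inert, and the mixed‑anhydride/DMAP conditions avoid ketene formation, so the acid's α‑stereocentre should be preserved.

Step 15
Reactants: 26 (3aS,5R,6S,7R,8S,8aR)-5-(tert-butyldimethylsilyloxy)-7-hydroxy-6-methyl-3-methylidene-2-oxo-7-[(3S)-3-(triisopropylsilyloxy)but-1-yn-1-yl]octahydro-2H-cyclohepta[b]furan-8-yl (2S)-2-methylbutanoate
Product: 28 (3aS,5R,6S,7S,8S,8aR)-5-(tert-butyldimethylsilyloxy)-7-hydroxy-6-methyl-3-methylidene-2-oxo-7-[(3S)-3-(triisopropylsilyloxy)butanoyl]octahydro-2H-cyclohepta[b]furan-8-yl (2S)-2-methylbutanoate, via cyclic carbonate 27 (not isolated)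
Conditions: AgOAc (10 mol %), DBU (0.5 equiv), CO2 (1 atm), MeCN/H2O, rt → 40 °C
Reagents that add atoms: carbon dioxide, O=C=O (delivers the ketone oxygen through the carbonate and is returned); water, O
Why: In this CO2‑promoted, silver‑catalysed hydration of a propargylic alcohol, the carbonate of the tertiary hydroxyl adds 5‑exo‑dig to the silver‑activated alkyne and water then opens the alkylidene carbonate with loss of CO2, so the carbonyl can only appear on the alkyne carbon attached to C7, every other hydroxyl being silylated or acylated.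

Step 16
Reactants: 28 (3aS,5R,6S,7S,8S,8aR)-5-(tert-butyldimethylsilyloxy)-7-hydroxy-6-methyl-3-methylidene-2-oxo-7-[(3S)-3-(triisopropylsilyloxy)butanoyl]octahydro-2H-cyclohepta[b]furan-8-yl (2S)-2-methylbutanoate
Product: 29 (3aS,5R,6S,7S,8S,8aR)-5,7-dihydroxy-7-[(3S)-3-hydroxybutanoyl]-6-methyl-3-methylidene-2-oxooctahydro-2H-cyclohepta[b]furan-8-yl (2S)-2-methylbutanoate (CNP0291806.1)
Conditions: HF (48 % aq.), MeCN, 0 °C → rt
Reagents that add atoms: none
Why: Acidic fluoride desilylation should remove both secondary silyl ethers under non‑basic conditions that spare the methylene lactone, the ester and the β‑hydroxy ketone, with no stereocentre affected.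

Compound list
1 | (E)-4-methoxybut-3-en-2-one | CO/C=C/C(C)=O | starting material
2 | lithium (E)-4-methoxybuta-1,3-dien-2-olate (kinetic enolate of 1) | [Li]OC(=C)/C=C/OC | intermediate
3 | (E)-1-methoxypent-1-en-3-one | CCC(=O)/C=C/OC | intermediate
4 | (1E,3Z)-1-methoxy-3-(trimethylsilyloxy)penta-1,3-diene | CO/C=C/C(O[Si](C)(C)C)=C/C | intermediate
5 | 3-(tert-butyldimethylsilyloxy)propanal | O=CCCO[Si](C)(C)C(C)(C)C | starting material
6 | (2R,5S,6R)-6-[2-(tert-butyldimethylsilyloxy)ethyl]-2-methoxy-5-methyl-4-(trimethylsilyloxy)-5,6-dihydro-2H-pyran (all-cis cycloadduct) | CC(C)(C)[Si](C)(C)OCC[C@H]1O[C@@H](OC)C=C(O[Si](C)(C)C)[C@H]1C | intermediate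
7 | (2R,3S)-2-[2-(tert-butyldimethylsilyloxy)ethyl]-3-methyl-2,3-dihydro-4H-pyran-4-one | CC(C)(C)[Si](C)(C)OCC[C@H]1OC=CC(=O)[C@H]1C | intermediate
8 | (1R,3R,4S,6S)-3-[2-(tert-butyldimethylsilyloxy)ethyl]-4-methyl-2,7-dioxabicyclo[4.1.0]heptan-5-one (epoxide anti to both substituents) | CC(C)(C)[Si](C)(C)OCC[C@H]1O[C@@H]2O[C@@H]2C(=O)[C@H]1C | intermediate
9 | (2R,3S,5S,6R)-6-[2-(tert-butyldimethylsilyloxy)ethyl]-3-hydroxy-2-[(4-methoxybenzyl)oxy]-5-methyltetrahydro-4H-pyran-4-one | CC(C)(C)[Si](C)(C)OCC[C@H]1O[C@@H](OCc2ccc(OC)cc2)[C@H](O)C(=O)[C@H]1C | intermediate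
10 | (S)-but-3-yn-2-ol | C#C[C@H](C)O | starting material
11 | (S)-(but-3-yn-2-yloxy)triisopropylsilane | C#C[C@H](C)O[Si](C(C)C)(C(C)C)C(C)C | intermediate
12 | lithium acetylide of 11 | [Li]C#C[C@H](C)O[Si](C(C)C)(C(C)C)C(C)C | intermediate
13 | (2R,3R,4R,5S,6R)-6-[2-(tert-butyldimethylsilyloxy)ethyl]-2-[(4-methoxybenzyl)oxy]-5-methyl-4-[(3S)-3-(triisopropylsilyloxy)but-1-yn-1-yl]tetrahydro-2H-pyran-3,4-diol | CC(C)(C)[Si](C)(C)OCC[C@H]1O[C@@H](OCc2ccc(OC)cc2)[C@H](O)[C@](O)(C#C[C@H](C)O[Si](C(C)C)(C(C)C)C(C)C)[C@H]1C | intermediate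
14 | (2R,3R,4R,5S,6R)-6-(2-hydroxyethyl)-2-[(4-methoxybenzyl)oxy]-5-methyl-4-[(3S)-3-(triisopropylsilyloxy)but-1-yn-1-yl]tetrahydro-2H-pyran-3,4-diol | OCC[C@H]1O[C@@H](OCc2ccc(OC)cc2)[C@H](O)[C@](O)(C#C[C@H](C)O[Si](C(C)C)(C(C)C)C(C)C)[C@H]1C | intermediate
15 | 2-[(2R,3S,4R,5R,6R)-4,5-dihydroxy-6-[(4-methoxybenzyl)oxy]-3-methyl-4-[(3S)-3-(triisopropylsilyloxy)but-1-yn-1-yl]tetrahydro-2H-pyran-2-yl]acetaldehyde | O=CC[C@H]1O[C@@H](OCc2ccc(OC)cc2)[C@H](O)[C@](O)(C#C[C@H](C)O[Si](C(C)C)(C(C)C)C(C)C)[C@H]1C | intermediate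
16 | methyl acrylate | C=CC(=O)OC | starting material
17 | methyl 2-{1-hydroxy-2-[(2R,3S,4R,5R,6R)-4,5-dihydroxy-6-[(4-methoxybenzyl)oxy]-3-methyl-4-[(3S)-3-(triisopropylsilyloxy)but-1-yn-1-yl]tetrahydro-2H-pyran-2-yl]ethyl}prop-2-enoate (both carbinol epimers) | COC(=O)C(=C)C(O)C[C@H]1O[C@@H](OCc2ccc(OC)cc2)[C@H](O)[C@](O)(C#C[C@H](C)O[Si](C(C)C)(C(C)C)C(C)C)[C@H]1C | intermediate
18 | methyl (2Z)-2-(bromomethyl)-4-[(2R,3S,4R,5R,6R)-4,5-dihydroxy-6-[(4-methoxybenzyl)oxy]-3-methyl-4-[(3S)-3-(triisopropylsilyloxy)but-1-yn-1-yl]tetrahydro-2H-pyran-2-yl]but-2-enoate | COC(=O)/C(CBr)=C/C[C@H]1O[C@@H](OCc2ccc(OC)cc2)[C@H](O)[C@](O)(C#C[C@H](C)O[Si](C(C)C)(C(C)C)C(C)C)[C@H]1C | intermediate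
19 | methyl (2Z)-2-(bromomethyl)-4-[(2R,3S,4R,5R)-4,5,6-trihydroxy-3-methyl-4-[(3S)-3-(triisopropylsilyloxy)but-1-yn-1-yl]tetrahydro-2H-pyran-2-yl]but-2-enoate (lactol, anomers) | COC(=O)/C(CBr)=C/C[C@H]1OC(O)[C@H](O)[C@](O)(C#C[C@H](C)O[Si](C(C)C)(C(C)C)C(C)C)[C@H]1C | intermediate
20 | allylindium form of 19 (C–In in place of C–Br, drawn with monovalent indium) | COC(=O)/C(C[In])=C/C[C@H]1OC(O)[C@H](O)[C@](O)(C#C[C@H](C)O[Si](C(C)C)(C(C)C)C(C)C)[C@H]1C | intermediate
21 | methyl 2-(2,3,4,6-tetrahydroxy-5-methyl-4-alkynylcycloheptyl)prop-2-enoate, ring closed but not yet lactonised, ring carbons configured as in 22 | C=C(C(=O)OC)[C@@H]1C[C@@H](O)[C@H](C)[C@@](O)(C#C[C@H](C)O[Si](C(C)C)(C(C)C)C(C)C)[C@@H](O)[C@@H]1O | intermediate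
22 | (3aS,5R,6S,7R,8S,8aR)-5,7,8-trihydroxy-6-methyl-3-methylidene-7-[(3S)-3-(triisopropylsilyloxy)but-1-yn-1-yl]octahydro-2H-cyclohepta[b]furan-2-one | C=C1C(=O)O[C@@H]2[C@H]1C[C@@H](O)[C@H](C)[C@@](O)(C#C[C@H](C)O[Si](C(C)C)(C(C)C)C(C)C)[C@H]2O | intermediate
23 | (3aS,5R,6S,7R,8S,8aR)-5-(tert-butyldimethylsilyloxy)-7,8-dihydroxy-6-methyl-3-methylidene-7-[(3S)-3-(triisopropylsilyloxy)but-1-yn-1-yl]octahydro-2H-cyclohepta[b]furan-2-one | C=C1C(=O)O[C@@H]2[C@H]1C[C@@H](O[Si](C)(C)C(C)(C)C)[C@H](C)[C@@](O)(C#C[C@H](C)O[Si](C(C)C)(C(C)C)C(C)C)[C@H]2O | intermediate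
24 | (S)-2-methylbutanoic acid | CC[C@H](C)C(=O)O | starting material
25 | (S)-2-methylbutanoic 2,4,6-trichlorobenzoic anhydride | CC[C@H](C)C(=O)OC(=O)c1c(Cl)cc(Cl)cc1Cl | intermediate
26 | (3aS,5R,6S,7R,8S,8aR)-5-(tert-butyldimethylsilyloxy)-7-hydroxy-6-methyl-3-methylidene-2-oxo-7-[(3S)-3-(triisopropylsilyloxy)but-1-yn-1-yl]octahydro-2H-cyclohepta[b]furan-8-yl (2S)-2-methylbutanoate | C=C1C(=O)O[C@@H]2[C@H]1C[C@@H](O[Si](C)(C)C(C)(C)C)[C@H](C)[C@@](O)(C#C[C@H](C)O[Si](C(C)C)(C(C)C)C(C)C)[C@H]2OC(=O)[C@@H](C)CC | intermediate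
27 | cyclic carbonate of 26: 1,3-dioxolan-2-one spiro-fused at C7 (O-7 and the adjacent former alkyne carbon in the ring) carrying a (Z)-[(2S)-2-(triisopropylsilyloxy)propylidene] group | C=C1C(=O)O[C@@H]2[C@H]1C[C@@H](O[Si](C)(C)C(C)(C)C)[C@H](C)[C@]3(OC(=O)O/C3=C\[C@H](C)O[Si](C(C)C)(C(C)C)C(C)C)[C@H]2OC(=O)[C@@H](C)CC | intermediate
28 | (3aS,5R,6S,7S,8S,8aR)-5-(tert-butyldimethylsilyloxy)-7-hydroxy-6-methyl-3-methylidene-2-oxo-7-[(3S)-3-(triisopropylsilyloxy)butanoyl]octahydro-2H-cyclohepta[b]furan-8-yl (2S)-2-methylbutanoate | C=C1C(=O)O[C@@H]2[C@H]1C[C@@H](O[Si](C)(C)C(C)(C)C)[C@H](C)[C@@](O)(C(=O)C[C@H](C)O[Si](C(C)C)(C(C)C)C(C)C)[C@H]2OC(=O)[C@@H](C)CC | intermediate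
29 | (3aS,5R,6S,7S,8S,8aR)-5,7-dihydroxy-7-[(3S)-3-hydroxybutanoyl]-6-methyl-3-methylidene-2-oxooctahydro-2H-cyclohepta[b]furan-8-yl (2S)-2-methylbutanoate (CNP0291806.1) | C=C1C(=O)O[C@@H]2[C@H]1C[C@@H](O)[C@H](C)[C@@](O)(C(=O)C[C@H](C)O)[C@H]2OC(=O)[C@@H](C)CC | target

Total step count: 16. Longest linear sequence: 15 steps (steps 1–4 and 6–16, from compound 1); step 5 lies on the side branch.

Steps most likely to fail

Step 12 (key ring closure). Intermolecular allylation or protonolysis of the carbon–indium bond may outrun the seven‑membered ring closure, or chelation control may be lost so that the wrong aldehyde face is attacked. The fallback sets out from bromide 18. Borylation with B2pin2 under Pd2(dba)3 catalysis (zerovalent palladium) should give the allyl pinacolboronate F1 with the alkene geometry retained. DDQ then releases the lactol boronate F2, an isolable and geometrically defined allylmetal. On warming in toluene it should undergo uncatalysed intramolecular allylboration of the lactol aldehyde through a closed chair transition state, and the borate closes the lactone on mild acidic work‑up. The route is rejoined at 22.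

Step 9 (Morita–Baylis–Hillman reaction). The amine‑catalysed addition may be slow, and during the long exposure the β‑alkoxy aldehyde may lose the ring oxygen by elimination or condense with itself. The fallback sets out from aldehyde 15. Aldol addition of the lithium enolate of methyl 3‑(dimethylamino)propanoate (excess, THF, −78 °C) should give the β‑hydroxy amino ester F3 quickly at low temperature. N‑methylation with MeI gives the ammonium iodide F4, and DBU then eliminates trimethylamine. The route is rejoined at 17.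

Step 15 (alkyne hydration). Carboxylation and cyclisation at the hindered tertiary carbinol may be slow, and prolonged contact with the amidine base may cause conjugate addition to the methylene lactone, β‑elimination of the silyloxy group or a ketol shift. The fallback sets out from 26. Both silyl ethers are removed first (aq. HF, MeCN) to give the alkynyl triol ester F5. Ph3PAuCl/AgOTf (cationic monovalent gold) in wet dioxane should then let the C5 hydroxyl, which is cis to the alkynyl group, add 5‑exo‑dig to the alkyne carbon next to C7, giving the bridged enol ether F6. Hydrolysis in the same flask gives the hydroxy ketone, so the route is rejoined directly at the target 29.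

Further compounds
F1 | step 12 | methyl 4-[(2R,3S,4R,5R,6R)-4,5-dihydroxy-6-[(4-methoxybenzyl)oxy]-3-methyl-4-[(3S)-3-(triisopropylsilyloxy)but-1-yn-1-yl]tetrahydro-2H-pyran-2-yl]-2-[(4,4,5,5-tetramethyl-1,3,2-dioxaborolan-2-yl)methyl]but-2-enoate (alkene geometry as in 18) | COC(=O)/C(CB1OC(C)(C)C(C)(C)O1)=C/C[C@H]1O[C@@H](OCc2ccc(OC)cc2)[C@H](O)[C@](O)(C#C[C@H](C)O[Si](C(C)C)(C(C)C)C(C)C)[C@H]1C
F2 | step 12 | lactol of F1 (anomeric hydroxyl free, anomers) | COC(=O)/C(CB1OC(C)(C)C(C)(C)O1)=C/C[C@H]1OC(O)[C@H](O)[C@](O)(C#C[C@H](C)O[Si](C(C)C)(C(C)C)C(C)C)[C@H]1C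
F3 | step 9 | methyl 2-[(dimethylamino)methyl]-3-hydroxy-4-[(2R,3S,4R,5R,6R)-4,5-dihydroxy-6-[(4-methoxybenzyl)oxy]-3-methyl-4-[(3S)-3-(triisopropylsilyloxy)but-1-yn-1-yl]tetrahydro-2H-pyran-2-yl]butanoate (diastereomers at the two new centres) | COC(=O)C(CN(C)C)C(O)C[C@H]1O[C@@H](OCc2ccc(OC)cc2)[C@H](O)[C@](O)(C#C[C@H](C)O[Si](C(C)C)(C(C)C)C(C)C)[C@H]1C
F4 | step 9 | trimethylammonium iodide derived from F3 by N-methylation | COC(=O)C(C[N+](C)(C)C)C(O)C[C@H]1O[C@@H](OCc2ccc(OC)cc2)[C@H](O)[C@](O)(C#C[C@H](C)O[Si](C(C)C)(C(C)C)C(C)C)[C@H]1C.[I-]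
F5 | step 15 | (3aS,5R,6S,7R,8S,8aR)-5,7-dihydroxy-7-[(3S)-3-hydroxybut-1-yn-1-yl]-6-methyl-3-methylidene-2-oxooctahydro-2H-cyclohepta[b]furan-8-yl (2S)-2-methylbutanoate | C=C1C(=O)O[C@@H]2[C@H]1C[C@@H](O)[C@H](C)[C@@](O)(C#C[C@H](C)O)[C@H]2OC(=O)[C@@H](C)CC
F6 | step 15 | bridged enol ether of F5: O-5 bonded to the alkyne carbon next to C7, exocyclic (Z)-[(2S)-2-hydroxypropylidene] group | C=C1C(=O)O[C@@H]2[C@H]1C[C@H]3O/C(=C\[C@H](C)O)[C@](O)([C@H]3C)[C@H]2OC(=O)[C@@H](C)CC
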